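**Retrosynthetic overview**
1. The last two bonds are C10=C11 and C10'=C11': two Horner–Wadsworth–Emmons olefinations join the ring A phosphonate 14 and the ring B phosphonate 18 to the C12 dialdehyde 24 (C11 to C11').
2. Ring B is not built separately: it is the ring A alcohol 14 after hydroxyl-directed epoxidation of C4=C5, Mitsunobu inversion at C3 and hydride opening at C4, which gives the 3'R,5'S trans-diol.
3. Ring A: the C3 stereocentre comes from Corey–Bakshi–Shibata reduction of trienone 13, and 13 comes from 12 by protodesilylation at C4.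
4. Key disconnection: C3–C4 and C5–C6 of ring A, made in one rhodium-catalysed hydroacylative [4+2] annulation of 4-alkynal 10 with silylpropyne 11. The enabling feature is that ring A at the ketone level is a 4-alkylidenecyclohex-2-enone (C3=O, C4=C5, exocyclic C6=C7 with C7–H cis to C5): its C3–C2–C1(Me2)–C6≡C7 array is a 4-alkynal and its C4=C5–CH3 unit is an alkyne.
5. Ring order: the ring A carbocycle (step 7) is the only ring closed; a temporary C4–C5 oxirane (step 10) is opened again in step 12 on the way to ring B.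

Key step: step 7

Remark: carotenoid locants are used throughout (ring A = C1–C6 with C4=C5, ring B = C1'–C6' with the two hydroxyls, chain C7–C15 and C15'–C7'); commercial 19 is an E/Z mixture and is taken to converge on the 2E products under the olefination conditions.

**Route**

Step 1
Reactants: 1 prop-2-yn-1-ol
Product: 3 (2E)-3-iodo-2-methylprop-2-en-1-ol, via alkenylalane 2 (not isolated)
Conditions: Me3Al (2.5 equiv), Cp2ZrCl2 (0.25 equiv), CH2Cl2, 0 °C to rt; then I2, THF, −30 to 0 °C
Reagents that add atoms: trimethylaluminium C[Al](C)C; iodine II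
Why: Zirconium-catalysed Negishi carboalumination adds methyl and aluminium syn across the alkyne with aluminium on the terminal carbon, and iodinolysis of the C–Al bond of 2 with retention gives the E iodide.

Step 2
Reactants: 3 (2E)-3-iodo-2-methylprop-2-en-1-ol
Product: 4 (1E)-3-bromo-1-iodo-2-methylprop-1-ene
Conditions: CBr4, PPh3, CH2Cl2, 0 °C
Reagents that add atoms: tetrabromomethane BrC(Br)(Br)Br
Why: Appel reaction: the primary allylic alcohol is displaced by bromide through its oxyphosphonium salt while the vinyl iodide is inert.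

Step 3
Reactants: 4 (1E)-3-bromo-1-iodo-2-methylprop-1-ene
Product: 5 diethyl [(2E)-3-iodo-2-methylprop-2-en-1-yl]phosphonate
Conditions: P(OEt)3 (neat), 100 °C
Reagents that add atoms: triethyl phosphite CCOP(OCC)OCC
Why: Michaelis–Arbuzov reaction at the primary allylic bromide; a vinyl iodide does not react with a phosphite without a nickel catalyst, and the E geometry is untouched.

Step 4
Reactants: 6 2,2-dimethylpent-4-enal
Product: 7 3,3-dimethylhex-5-en-1-yne
Conditions: dimethyl (1-diazo-2-oxopropyl)phosphonate, K2CO3, MeOH, 0 °C to rt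
Reagents that add atoms: dimethyl (1-diazo-2-oxopropyl)phosphonate CC(=O)C(=[N+]=[N-])P(=O)(OC)OC
Why: Seyferth–Gilbert homologation with the Ohira–Bestmann reagent converts the non-enolisable aldehyde into the terminal alkyne under mild carbonate conditions.

Step 5
Reactants: 7 3,3-dimethylhex-5-en-1-yne
Product: 9 3,3-dimethylpent-4-ynal, via ozonide 8 (not isolated)
Conditions: O3 (1.0 equiv, metered), CH2Cl2, −78 °C; then Me2S, −78 °C to rt
Reagents that add atoms: ozone [O-][O+]=O
Why: Ozonolysis with reductive work-up: ozone adds to the monosubstituted alkene far faster than to the terminal alkyne, so one equivalent should cleave only the vinyl group.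

Step 6
Reactants: 9 3,3-dimethylpent-4-ynal; 5 diethyl [(2E)-3-iodo-2-methylprop-2-en-1-yl]phosphonate
Product: 10 diethyl [(2E)-2,6,6-trimethyl-8-oxooct-2-en-4-yn-1-yl]phosphonate
Conditions: Pd(PPh3)2Cl2 (3 mol %), CuI (6 mol %), Et3N, THF, rt
Reagents that add atoms: none
Why: Sonogashira coupling: oxidative addition of zerovalent palladium into the C–I bond and coupling with the copper acetylide proceed with retention of the E geometry, and the amine base at room temperature should spare the aldehyde and the phosphonate.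

Step 7
Reactants: 10 diethyl [(2E)-2,6,6-trimethyl-8-oxooct-2-en-4-yn-1-yl]phosphonate; 11 trimethyl(prop-1-yn-1-yl)silane
Product: 12 diethyl {(2E)-2-methyl-4-[(1E)-2,6,6-trimethyl-4-oxo-3-(trimethylsilyl)cyclohex-2-en-1-ylidene]but-2-en-1-yl}phosphonate
Conditions: [Rh(dppe)]2(BF4)2 (5 mol %), 11 (3 equiv), acetone, 25–40 °C
Reagents that add atoms: none
Why: The aldehyde C–H bond of 10 adds oxidatively to the cationic rhodium centre, the Rh–H bond adds cis across the tethered C6≡C7 triple bond (H to C7, Rh to C6) to give a five-membered acyl(alkenyl)rhodacycle, 11 inserts into the Rh–C6 bond (C5–C6 formed), and reductive elimination of the acyl carbon with the silyl-bearing carbon forms C3–C4 and releases the catalyst. The closest known reaction type is the [Rh(dppe)]-catalysed hydroacylative [4+2] annulation of 4-alkynals with internal alkynes to 4-alkylidenecyclohex-2-enones. Ring A is closed in the [4+2] mode (four atoms C3–C2–C1–C6 of 10 plus C4 and C5 of 11) by reductive elimination from a seven-membered rhodacycle. No stereocentre is formed; the 6E geometry (C8 cis to C1, C7–H cis to C5) is fixed by the cis hydrometalation and the 8E bond is carried over from 10. The step needs one orientation of alkyne insertion and an intermolecular path that outruns intramolecular trans-hydroacylation to a cyclopentenone: the bulky SiMe3 group, which stabilises an adjacent carbon–metal bond, should stay on the rhodium-bound carbon as in Larock-type annulations of silylalkynes, so that the small methyl-bearing carbon bonds to the hindered C6, and the excess of 11 favours insertion.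

Step 8
Reactants: 12 diethyl {(2E)-2-methyl-4-[(1E)-2,6,6-trimethyl-4-oxo-3-(trimethylsilyl)cyclohex-2-en-1-ylidene]but-2-en-1-yl}phosphonate
Product: 13 diethyl {(2E)-2-methyl-4-[(1E)-2,6,6-trimethyl-4-oxocyclohex-2-en-1-ylidene]but-2-en-1-yl}phosphonate
Conditions: CF3CO2H (2 equiv), CH2Cl2, 0 °C; aqueous NaHCO3 work-up
Reagents that add atoms: none
Why: Acid-mediated protodesilylation of a vinylsilane: ipso-protonation at C4 gives a C5 cation stabilised by the β-silicon and by the C6=C7–C8=C9 diene, and loss of the silyl group to trifluoroacetate restores C4=C5; 12 has no stereocentre to lose.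

Step 9
Reactants: 13 diethyl {(2E)-2-methyl-4-[(1E)-2,6,6-trimethyl-4-oxocyclohex-2-en-1-ylidene]but-2-en-1-yl}phosphonate
Product: 14 diethyl {(2E)-4-[(1E,4S)-4-hydroxy-2,6,6-trimethylcyclohex-2-en-1-ylidene]-2-methylbut-2-en-1-yl}phosphonate
Conditions: (R)-2-methyl-CBS-oxazaborolidine (20 mol %), BH3·SMe2 (1.0 equiv), THF, −30 °C; MeOH quench
Reagents that add atoms: none
Why: Corey–Bakshi–Shibata reduction: the C4=C5 alkenyl arm acts as the large and C2H2 as the small substituent of the ketone, so the (R)-oxazaborolidine should deliver hydride to the face that gives the 3S alcohol by 1,2-reduction only.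

Step 10
Reactants: 14 diethyl {(2E)-4-[(1E,4S)-4-hydroxy-2,6,6-trimethylcyclohex-2-en-1-ylidene]-2-methylbut-2-en-1-yl}phosphonate
Product: 15 diethyl {(2E)-4-[(1R,2E,5S,6S)-5-hydroxy-1,3,3-trimethyl-7-oxabicyclo[4.1.0]heptan-2-ylidene]-2-methylbut-2-en-1-yl}phosphonate
Conditions: VO(acac)2 (5 mol %), t-BuOOH (1.5 equiv, decane solution), CH2Cl2, 0 °C
Reagents that add atoms: tert-butyl hydroperoxide CC(C)(C)OO
Why: Vanadium-catalysed hydroxyl-directed epoxidation: the C3 alkoxide binds vanadium and delivers the peroxide oxygen to the allylic C4=C5 bond on the face of the hydroxyl (sets 4S,5R, epoxide cis to OH), while the bishomoallylic C6=C7 and the remote C8=C9 bonds are not activated.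

Step 11
Reactants: 15 diethyl {(2E)-4-[(1R,2E,5S,6S)-5-hydroxy-1,3,3-trimethyl-7-oxabicyclo[4.1.0]heptan-2-ylidene]-2-methylbut-2-en-1-yl}phosphonate
Product: 16 (1R,2E,5R,6S)-2-[(2E)-4-(diethoxyphosphoryl)-3-methylbut-2-en-1-ylidene]-1,3,3-trimethyl-7-oxabicyclo[4.1.0]heptan-5-yl benzoate
Conditions: PPh3, DIAD, PhCO2H, THF, 0 °C to rt
Reagents that add atoms: benzoic acid OC(=O)c1ccccc1
Why: Mitsunobu reaction: SN2 displacement of the C3 oxyphosphonium ion by benzoate inverts C3 to R and places the ester trans to the epoxide; the quaternary epoxide carbon and the phosphonate do not take part.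

Step 12
Reactants: 16 (1R,2E,5R,6S)-2-[(2E)-4-(diethoxyphosphoryl)-3-methylbut-2-en-1-ylidene]-1,3,3-trimethyl-7-oxabicyclo[4.1.0]heptan-5-yl benzoate
Product: 18 diethyl {(2E)-4-[(1E,2S,4R)-2,4-dihydroxy-2,6,6-trimethylcyclohexylidene]-2-methylbut-2-en-1-yl}phosphonate, via trans-epoxy alcohol 17 (not isolated)
Conditions: NaAlH2(OCH2CH2OMe)2 (3.5 equiv), THF, −20 to 0 °C; Rochelle salt work-up
Reagents that add atoms: none
Why: Hydride cleavage of the benzoate gives the C3 alkoxyaluminate of 17 on the face opposite to the oxirane oxygen, which delivers hydride from the rear to the less substituted C4 (directed reductive opening of a 2,3-epoxy alcohol to a 1,3-diol), so the C5–O bond and its configuration are kept and the 3'R,5'S trans-diol of ring B results.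

Step 13
Reactants: 19 ethyl (2E)-4-(diethoxyphosphoryl)-3-methylbut-2-enoate (2.2 equiv); 20 1,4-dioxane-2,3-diol
Product: 22 diethyl (2E,4E,6E,8E)-3,8-dimethyldeca-2,4,6,8-tetraenedioate, via aldehyde ester 21 (not isolated)
Conditions: NaOEt (2.5 equiv), EtOH, 0 °C to rt
Reagents that add atoms: none
Why: Twofold Horner–Wadsworth–Emmons olefination of glyoxal (released from 20 by the alkoxide) with the vinylogous phosphonoacetate anion; the stabilised anion should give E disubstituted double bonds and mainly 2E,8E trisubstituted ones, and the symmetric all-E diester should be purified by crystallisation.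

Step 14
Reactants: 22 diethyl (2E,4E,6E,8E)-3,8-dimethyldeca-2,4,6,8-tetraenedioate
Product: 23 (2E,4E,6E,8E)-3,8-dimethyldeca-2,4,6,8-tetraene-1,10-diol
Conditions: i-Bu2AlH (4.5 equiv), CH2Cl2, −78 °C; Rochelle salt work-up
Reagents that add atoms: none
Why: 1,2-Reduction of the two conjugated ester groups by the aluminium hydride at low temperature gives the bis-allylic diol without touching the tetraene.

Step 15
Reactants: 23 (2E,4E,6E,8E)-3,8-dimethyldeca-2,4,6,8-tetraene-1,10-diol
Product: 24 (2E,4E,6E,8E)-3,8-dimethyldeca-2,4,6,8-tetraenedial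
Conditions: MnO2 (excess), CH2Cl2, rt, dark
Reagents that add atoms: none
Why: Allylic oxidation with MnO2 converts the two primary allylic alcohols into the conjugated dialdehyde without over-oxidation or double-bond isomerisation.

Step 16
Reactants: 14 diethyl {(2E)-4-[(1E,4S)-4-hydroxy-2,6,6-trimethylcyclohex-2-en-1-ylidene]-2-methylbut-2-en-1-yl}phosphonate; 24 (2E,4E,6E,8E)-3,8-dimethyldeca-2,4,6,8-tetraenedial (4 equiv)
Product: 25 (2E,4E,6E,8E,10E,12E,14E)-14-[(4S)-4-hydroxy-2,6,6-trimethylcyclohex-2-en-1-ylidene]-3,8,12-trimethyltetradeca-2,4,6,8,10,12-hexaenal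
Conditions: KOtBu (2.1 equiv), THF, −30 °C; then transfer into 24, THF, −78 to 0 °C, dark
Reagents that add atoms: none
Why: Horner–Wadsworth–Emmons olefination: the allylic phosphonate anion of 14 (the C3 alkoxide forms as well) attacks one formyl group through its α-carbon C10 and syn-elimination of phosphate should give the E C10=C11 bond; inverse addition to excess 24 limits double olefination, and C3 is not touched.

Step 17
Reactants: 25 (2E,4E,6E,8E,10E,12E,14E)-14-[(4S)-4-hydroxy-2,6,6-trimethylcyclohex-2-en-1-ylidene]-3,8,12-trimethyltetradeca-2,4,6,8,10,12-hexaenal; 18 diethyl {(2E)-4-[(1E,2S,4R)-2,4-dihydroxy-2,6,6-trimethylcyclohexylidene]-2-methylbut-2-en-1-yl}phosphonate (1.3 equiv)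
Product: 26 (3S,3'R,5'S,6E,6'E)-all-E-4,5'-retro-β,β-carotene-3,3',5'-triol (CNP0269135.1)
Conditions: KOtBu (4.5 equiv), THF, −30 to 0 °C, dark, argon; pH 7 buffer work-up
Reagents that add atoms: none
Why: Horner–Wadsworth–Emmons olefination of the C26 aldehyde with the C10' phosphonate anion of 18 forms the last E double bond C10'=C11'; the three hydroxyls are carried as alkoxides, no stereocentre is affected, and minor Z isomers should be removable by crystallisation.

**Compound list**
1 | prop-2-yn-1-ol | C#CCO | starting material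
2 | dimethylaluminium (2E)-3-(dimethylalumanyl)-2-methylprop-2-en-1-olate | C[Al](C)OC/C(C)=C/[Al](C)C | intermediate
3 | (2E)-3-iodo-2-methylprop-2-en-1-ol | OC/C(C)=C/I | intermediate
4 | (1E)-3-bromo-1-iodo-2-methylprop-1-ene | BrC/C(C)=C/I | intermediate
5 | diethyl [(2E)-3-iodo-2-methylprop-2-en-1-yl]phosphonate | CCOP(=O)(OCC)C/C(C)=C/I | intermediate
6 | 2,2-dimethylpent-4-enal | C=CCC(C)(C)C=O | starting material
7 | 3,3-dimethylhex-5-en-1-yne | C=CCC(C)(C)C#C | intermediate
8 | 3-(2,2-dimethylbut-3-yn-1-yl)-1,2,4-trioxolane | C#CC(C)(C)CC1OCOO1 | intermediate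
9 | 3,3-dimethylpent-4-ynal | C#CC(C)(C)CC=O | intermediate
10 | diethyl [(2E)-2,6,6-trimethyl-8-oxooct-2-en-4-yn-1-yl]phosphonate | CCOP(=O)(OCC)C/C(C)=C/C#CC(C)(C)CC=O | intermediate
11 | trimethyl(prop-1-yn-1-yl)silane | CC#C[Si](C)(C)C | starting material
12 | diethyl {(2E)-2-methyl-4-[(1E)-2,6,6-trimethyl-4-oxo-3-(trimethylsilyl)cyclohex-2-en-1-ylidene]but-2-en-1-yl}phosphonate | CCOP(=O)(OCC)C/C(C)=C/C=C1/C(C)=C([Si](C)(C)C)C(=O)CC1(C)C | intermediate
13 | diethyl {(2E)-2-methyl-4-[(1E)-2,6,6-trimethyl-4-oxocyclohex-2-en-1-ylidene]but-2-en-1-yl}phosphonate | CCOP(=O)(OCC)C/C(C)=C/C=C1/C(C)=CC(=O)CC1(C)C | intermediate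
14 | diethyl {(2E)-4-[(1E,4S)-4-hydroxy-2,6,6-trimethylcyclohex-2-en-1-ylidene]-2-methylbut-2-en-1-yl}phosphonate | CCOP(=O)(OCC)C/C(C)=C/C=C1/C(C)=C[C@@H](O)CC1(C)C | intermediate
15 | diethyl {(2E)-4-[(1R,2E,5S,6S)-5-hydroxy-1,3,3-trimethyl-7-oxabicyclo[4.1.0]heptan-2-ylidene]-2-methylbut-2-en-1-yl}phosphonate | CCOP(=O)(OCC)C/C(C)=C/C=C1/[C@@]2(C)O[C@H]2[C@@H](O)CC1(C)C | intermediate
16 | (1R,2E,5R,6S)-2-[(2E)-4-(diethoxyphosphoryl)-3-methylbut-2-en-1-ylidene]-1,3,3-trimethyl-7-oxabicyclo[4.1.0]heptan-5-yl benzoate | CCOP(=O)(OCC)C/C(C)=C/C=C1/[C@@]2(C)O[C@H]2[C@H](OC(=O)c3ccccc3)CC1(C)C | intermediate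
17 | diethyl {(2E)-4-[(1R,2E,5R,6S)-5-hydroxy-1,3,3-trimethyl-7-oxabicyclo[4.1.0]heptan-2-ylidene]-2-methylbut-2-en-1-yl}phosphonate | CCOP(=O)(OCC)C/C(C)=C/C=C1/[C@@]2(C)O[C@H]2[C@H](O)CC1(C)C | intermediate
18 | diethyl {(2E)-4-[(1E,2S,4R)-2,4-dihydroxy-2,6,6-trimethylcyclohexylidene]-2-methylbut-2-en-1-yl}phosphonate | CCOP(=O)(OCC)C/C(C)=C/C=C1\C(C)(C)C[C@@H](O)C[C@]1(C)O | intermediate
19 | ethyl (2E)-4-(diethoxyphosphoryl)-3-methylbut-2-enoate | CCOC(=O)/C=C(\C)CP(=O)(OCC)OCC | starting material
20 | 1,4-dioxane-2,3-diol | OC1OCCOC1O | starting material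
21 | ethyl (2E,4E)-3-methyl-6-oxohexa-2,4-dienoate | CCOC(=O)/C=C(C)/C=C/C=O | intermediate
22 | diethyl (2E,4E,6E,8E)-3,8-dimethyldeca-2,4,6,8-tetraenedioate | CCOC(=O)/C=C(C)/C=C/C=C/C(C)=C/C(=O)OCC | intermediate
23 | (2E,4E,6E,8E)-3,8-dimethyldeca-2,4,6,8-tetraene-1,10-diol | OC/C=C(C)/C=C/C=C/C(C)=C/CO | intermediate
24 | (2E,4E,6E,8E)-3,8-dimethyldeca-2,4,6,8-tetraenedial | O=C/C=C(C)/C=C/C=C/C(C)=C/C=O | intermediate
25 | (2E,4E,6E,8E,10E,12E,14E)-14-[(4S)-4-hydroxy-2,6,6-trimethylcyclohex-2-en-1-ylidene]-3,8,12-trimethyltetradeca-2,4,6,8,10,12-hexaenal | CC1=C[C@@H](O)CC(C)(C)\C1=C/C=C(C)/C=C/C=C(C)/C=C/C=C/C(C)=C/C=O | intermediate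
26 | (3S,3'R,5'S,6E,6'E)-all-E-4,5'-retro-β,β-carotene-3,3',5'-triol | CC1=C[C@@H](O)CC(C)(C)\C1=C/C=C(C)/C=C/C=C(C)/C=C/C=C/C(C)=C/C=C/C(C)=C/C=C1\C(C)(C)C[C@@H](O)C[C@]1(C)O | target

**Step count and risks**
Total step count: 17. Longest linear sequence: 11 steps (1, 2, 3, 6, 7, 8, 9, 10, 11, 12, 17).

Steps most likely to fail:

Step 7. What may go wrong: silylpropyne 11 inserts in the reverse orientation, or intramolecular trans-hydroacylation of 10 to a cyclopentenone (or decarbonylation) outruns the intermolecular insertion. Fallback: the same two bonds are made one after the other by known chemistry, setting out from 10. Addition of prop-1-ynylmagnesium bromide (THF, −78 °C) forms C3–C4 and gives the propargylic alcohol F1. Hydroxyl-directed trans-hydroalumination with NaAlH2(OCH2CH2OMe)2 followed by iodinolysis gives the (Z)-iodo allylic alcohol F2, and Dess–Martin oxidation gives the (Z)-β-iodo enone F3. A reductive Heck cyclisation (Pd(OAc)2, PPh3, HCO2Na, DMF, 60 °C) then closes ring A: 6-exo-dig syn-carbopalladation of C6≡C7 by the C5–Pd bond forms C5–C6, and formate reduction of the C7–Pd bond with retention gives the same 6E geometry. The fallback comes back to the route at 13, so steps 7 and 8 are bypassed.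

Step 11. What may go wrong: slow displacement at the hindered C3 oxyphosphonium ion, with elimination or opening of the neighbouring oxirane taking over; the subsequent hydride step could also attack the phosphonate. Fallback: setting out from 15, Dess–Martin oxidation (NaHCO3, CH2Cl2) gives the epoxy ketone F4. SmI2 (THF/MeOH, −90 °C) cleaves the C4–O bond reductively to the tertiary β-hydroxy ketone F5. Evans–Saksena reduction with Me4NBH(OAc)3 (MeCN/AcOH, −30 °C) delivers hydride intramolecularly from the C5 oxygen and gives the 1,3-anti diol. The fallback comes back to the route at 18 and bypasses steps 11 and 12.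

Step 16. What may go wrong: olefination at both formyl groups of 24, attack of the extended anion of 14 through its γ-carbon, and base-induced self-condensation of the dialdehyde. Fallback: the two ends of the central unit are differentiated before coupling, setting out from 23. Monosilylation (NaH, 1 equiv; t-BuMe2SiCl, THF) gives the mono-silyl ether F6, and MnO2 gives the silyloxy aldehyde F7. Olefination of F7 with the anion of 14 (KOtBu, THF) gives the C26 silyl ether F8, and Bu4NF removes the silyl group to give the C26 diol F9. Primary-selective oxidation (TEMPO, PhI(OAc)2, CH2Cl2) then comes back to the route at 25.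

**Further compounds**
F1 | step 7 | diethyl [(2E)-8-hydroxy-2,6,6-trimethylundec-2-ene-4,9-diyn-1-yl]phosphonate | CCOP(=O)(OCC)C/C(C)=C/C#CC(C)(C)CC(O)C#CC
F2 | step 7 | diethyl [(2E,9Z)-8-hydroxy-10-iodo-2,6,6-trimethylundeca-2,9-dien-4-yn-1-yl]phosphonate | CCOP(=O)(OCC)C/C(C)=C/C#CC(C)(C)CC(O)/C=C(\I)C
F3 | step 7 | diethyl [(2E,9Z)-10-iodo-2,6,6-trimethyl-8-oxoundeca-2,9-dien-4-yn-1-yl]phosphonate | CCOP(=O)(OCC)C/C(C)=C/C#CC(C)(C)CC(=O)/C=C(\I)C
F4 | step 11 | diethyl {(2E)-2-methyl-4-[(1R,2E,6R)-1,3,3-trimethyl-5-oxo-7-oxabicyclo[4.1.0]heptan-2-ylidene]but-2-en-1-yl}phosphonate | CCOP(=O)(OCC)C/C(C)=C/C=C1/[C@@]2(C)O[C@H]2C(=O)CC1(C)C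
F5 | step 11 | diethyl {(2E)-4-[(1E,2S)-2-hydroxy-2,6,6-trimethyl-4-oxocyclohexylidene]-2-methylbut-2-en-1-yl}phosphonate | CCOP(=O)(OCC)C/C(C)=C/C=C1\C(C)(C)CC(=O)C[C@]1(C)O
F6 | step 16 | (2E,4E,6E,8E)-10-{[tert-butyl(dimethyl)silyl]oxy}-3,8-dimethyldeca-2,4,6,8-tetraen-1-ol | OC/C=C(C)/C=C/C=C/C(C)=C/CO[Si](C)(C)C(C)(C)C
F7 | step 16 | (2E,4E,6E,8E)-10-{[tert-butyl(dimethyl)silyl]oxy}-3,8-dimethyldeca-2,4,6,8-tetraenal | O=C/C=C(C)/C=C/C=C/C(C)=C/CO[Si](C)(C)C(C)(C)C
F8 | step 16 | (1S,4E)-4-[(2E,4E,6E,8E,10E,12E)-14-{[tert-butyl(dimethyl)silyl]oxy}-3,7,12-trimethyltetradeca-2,4,6,8,10,12-hexaen-1-ylidene]-3,5,5-trimethylcyclohex-2-en-1-ol | CC1=C[C@@H](O)CC(C)(C)\C1=C/C=C(C)/C=C/C=C(C)/C=C/C=C/C(C)=C/CO[Si](C)(C)C(C)(C)C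
F9 | step 16 | (1S,4E)-4-[(2E,4E,6E,8E,10E,12E)-14-hydroxy-3,7,12-trimethyltetradeca-2,4,6,8,10,12-hexaen-1-ylidene]-3,5,5-trimethylcyclohex-2-en-1-ol | CC1=C[C@@H](O)CC(C)(C)\C1=C/C=C(C)/C=C/C=C(C)/C=C/C=C/C(C)=C/CO
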